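In a one-step world target would simply track the electrophile charged. Here the solid must dissolve first, so dissolved electrophile stands between refill and use.

| flask | solid electrophile | nucleophile | free base | remark | time |
|---|---|---|---|---|---|
| Friday's | 0.10 M | 0.30 M | 0.60 M | run made earlier |  |
| Wednesday's | 0.15 M | 0.30 M | 0.60 M | run made earlier |  |
| Thursday's | 0.20 M | 0.60 M | 0.60 M | run made earlier |  |
| flask | 0.20 M | 0.300 M | 0.600 M |  | 20 h |

| run | time / h | target / % | electrophile / % | solid electrophile / % |
|---|---|---|---|---|
| Friday's | 1.00 | 0 | 9.8 | 90.0 |
| Friday's | 3.00 | 2.4 | 25.5 | 72.1 |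
| Friday's | 6.00 | 10.2 | 38.5 | 51.0 |
| Friday's | 8.00 | 15.6 | 45.7 | 39.8 |
| Friday's | 12.0 | 27.9 | 50.1 | 20.8 |
| Friday's | 15.0 | 38.0 | 53.9 | 8.7 |
| Friday's | 20.0 | 53.3 | 46.6 | 0.3 |
| Wednesday's | 3.00 | 2.0 | 17.0 | 81.1 |
| Wednesday's | 6.00 | 6.9 | 25.9 | 66.7 |
| Wednesday's | 8.00 | 11.5 | 29.7 | 61.5 |
| Wednesday's | 12.0 | 18.9 | 33.8 | 47.2 |
| Wednesday's | 15.0 | 24.8 | 36.1 | 38.7 |
| Wednesday's | 20.0 | 36.2 | 37.9 | 25.4 |
| Thursday's | 2.00 | 0.3 | 8.4 | 89.6 |
| Thursday's | 5.00 | 6.2 | 14.8 | 78.5 |
| Thursday's | 10.0 | 18.6 | 20.1 | 62.6 |
| Thursday's | 15.0 | 31.0 | 21.2 | 48.0 |
| Thursday's | 20.0 | 44.6 | 21.9 | 33.4 |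

(each reading ± 0.5 percentage points)

- given per volume of solution although it is solid: solid electrophile
- at the start none of the solid electrophile is in solution
- electrophile means what is dissolved; the solid is not counted in it

- dawn: doubling the dissolution coefficient of the solid electrophile, all else as stated
- winter: doubling the amount of nucleophile, all else as stated
- noon: doubling the solubility of the solid electrophile, all else as stated
- summer: doubling the amount of free base, all else as stated

* target at 20 h, in percent of the solid electrophile charged
* concentration of electrophile in solution at 5.0 h, in percent of saturation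
* the change that raises the amount of target at 20 h, in percent of the solid electrophile charged most ("none" if none brings more than 2 percentage points) (dawn / winter / noon / summer / none)
* amount of target at 20 h, in percent of the solid electrophile charged, after dawn

1. Refill. Thursday's solid falls at 0.0104 M/h early, with electrophile near 0.00840 M, and at 0.00584 M/h late, with electrophile near 0.0431 M. I read a dissolution coefficient of 0.131 /h and a saturation of 0.0875 M. Friday's run, with half the charge, starts at 0.0100 M/h, so I leave the charge out.

2. Use. Late Thursday target gives 0.241 /M/h.

3. Number. For the flask the use-to-refill number is 0.549: pseudo-first-order use of dissolved electrophile over the dissolution coefficient. Electrophile climbs towards 64.6 % of saturation with a time constant of 4.91 h, shorter than the run.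

4. Outcome. I get 41.2 % of saturation at 5.0 h and 30.9 % target at 20 h.

5. Test. The flask draws about 0.118 M of its 0.20 M, so solid remains. But I held nucleophile at its charge, so my target runs high. Doubling solubility leaves the number alone but doubles the draw to 0.236 M, above the charge, so on this reckoning the solid gives out near 15.5 h. What is dissolved then goes on reacting, which gives 59.2 % target, again with nucleophile held at its charge. That is above Thursday's 44.6 %, so I pick noon, knowing that the figure runs high.

The forecast says 27 %, 41 %, noon and 36 %, on the ground that “dissolution is essentially independent of the solid present”. Its target is lower than mine.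

    electrophile + nucleophile → acid set free + target (k = 6.57 × 10⁻⁵ /M/s)
    nucleophile + acid set free ⇌ protonated nucleophile, settled at all times (K = 130 /M)
    acid set free + free base ⇌ salt of the base, settled at all times (K = 4780 /M)
    solid electrophile ⇌ electrophile, rate k4*(cs4 - [electrophile]) while solid is left; crystals form when [electrophile] > cs4 (solubility = 0.0860 M, k = 3.59 × 10⁻⁵ /s)

The flask gives 27.4 % and 40.9 %. Noon gains most, 22 percentage points, and dawn reaches 36.1 %. At 20.0 h the flask keeps 82 % of its nucleophile and 44.1 % as solid. The number puts electrophile there at 28.2 % of the charge, and the flask holds 28.5 %.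

With 0.34 M of solid the number is unchanged, so electrophile should stand at 16.6 % of that charge. The computed neighbour holds 16.8 %, with target 16.1 %.

All runs are simulated from invented constants; noise was put on by code.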